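I choose to reckon this flask by one quantity, the partner budget: the coupling partner charged as a percentage of the substrate charged, 80.0%. That stands below 100, so the coupling partner is the limiting reagent. I follow one substrate molecule. It takes one coupling partner to give intermediate and by-product, the intermediate becomes target, and at the fork the target stays or takes a second partner to give over-reaction product. Partner spent, counted on the same scale, is therefore conversion plus over-reaction product.

| setting | summer | flask |
|---|---|---|
| substrate | 0.60 M | 0.60 M |
| coupling partner | 0.48 M | 0.480 M |
| remark | the very flask that is asked about, followed so far |  |
| time |  | 5.0 d |

summer run (percent of the substrate charged)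

| time / h | substrate / % | target / % | over-reaction product / % |
|---|---|---|---|
| 6.00 | 63 | 8 | 3 |
| 12.0 | 52 | 21 | 15 |
| 20.0 | 46 | 23 | 23 |
| 25.0 | 47 | 24 | 23 |
| 30.0 | 47 | 28 | 27 |
| 40.0 | 45 | 28 | 28 |

(readings scatter by 1.5 percentage points)

- what was read earlier has a scatter of 1.5 percentage points, one standard deviation
- reactions considered so far: substrate + coupling partner -> intermediate + by-product; intermediate -> target; coupling partner + target -> over-reaction product
- the reaction counts as stopped when no species that holds the substrate changes by six tenths of a point or more over the second half of the time

* which holds at 5.0 d: what has brought the reaction to rest, or that it has not come to rest (the coupling partner has run out first / all of the substrate has reacted / it is still moving)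
* conversion of substrate at 5.0 d
* amount of target at 5.0 d, in percent of the substrate charged
* amount of over-reaction product at 5.0 d, in percent of the substrate charged

In the summer run, which is this same flask, the readings have the substrate falling 37 percentage points by 6.00 h, then 11 points over the next 6.00 h. Partner spent climbs towards the budget:

at 6.00 h: 40.0%
at 12.0 h: 63.0%
at 20.0 h: 77.0%
at 30.0 h: 80.0%

That last sum reads level with the budget, so I read the knee by then, within the scatter of the readings. At 40.0 h, target plus over-reaction product reads 56.0% against a conversion of 55.0%, so I count the intermediate as drained. The fork there reads 0.500 towards over-reaction product, which gives my level: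

conversion = budget / (1 + fork) = 53.3%
over-reaction product = budget − conversion = 26.7%
target = conversion − over-reaction product = 26.7%

The forecast says the coupling partner has run out first, with conversion 54% (52.5% to 55.5%), target 28% (26% to 30%) and over-reaction product 26% (24.5% to 28%), since “the partner is essentially gone”. My conversion stands 0.70 points below its value, my target 1.3 points below, and my over-reaction product 0.70 points above.

The flask gives the coupling partner has run out first, with conversion 54.2%, target 28.5% and over-reaction product 25.8%.

    substrate + coupling partner → intermediate + by-product (k = 5.67 × 10⁻⁵ M⁻¹ s⁻¹)
    intermediate → target (k = 4.10 × 10⁻⁵ s⁻¹)
    coupling partner + target → over-reaction product (k = 2.12 × 10⁻⁴ M⁻¹ s⁻¹)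

In this flask 0.00508% of the partner's charge stands at 2.50 d, and 0% at 5.00 d. Partner spent here comes to 80.0%, against the budget of 80.0%. The neighbour flask with 1.0 M of substrate has a budget of 48.0%. It ends with 0% of its partner, conversion 37.9% and over-reaction product 10.1%, so it has spent 48.0%.

All runs were generated by integration with constants of no real substance, noise included.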